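**Retrosynthetic overview**
- Target ← global desilylation ← bis-silyl macrolactone; its C6–C7 bond, ten-membered carbocycle and cis-fused α-methylene-γ-lactone form together in a chromium-catalysed, ligand-controlled intramolecular 2-(methoxycarbonyl)allylation of a seco bromo-ester Z-enal.
- Seco compound ← cross-metathesis with a bromomethyl acrylate, C8 esterification, Sharpless epoxidation (C1/C10) and reduction of an E-alkylidene butyrolactone.
- Alkylidene lactone ← Horner–Wadsworth–Emmons union (C1=C10) of a West aldehyde (C1–C6, C15) with an East phosphono-lactone (C7–C10, C14).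
- West ← asymmetric nickel/chromium alkenyl–aldehyde coupling (C3–C4) of a (Z)-iodobutenol ether; East ← (R)-5-(hydroxymethyl)butyrolactone; two side branches supply the bromo-acrylate and the (R)-acid.
- Ring order: sacrificial butyrolactone (carries C8) → oxirane → ten-membered carbocycle → α-methylene-γ-lactone.

Assumption: carbons are labelled by germacranolide numbering (C1/C10 oxirane, C3 carbinol, C4=C5 with C15 methyl, C6 lactone O–CH, C7, C8 ester carbinol, C9, C11=C13 exo-methylene, C12 lactone C=O, C14 CH2OH); paraformaldehyde is entered as formaldehyde.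

**Route**

Step 1
Reactants: 1 but-2-yn-1-ol
Product: 3 (Z)-3-iodobut-2-en-1-ol, via cyclic alkenylaluminate 2 (not isolated)
Conditions: NaAlH2(OCH2CH2OMe)2, THF, 0 °C to rt; then I2, −78 to 0 °C
Reagents that add atoms: iodine, [I][I]
Why: Hydroxyl-directed trans-hydroalumination of the propargylic alcohol puts aluminium on C3 cis to the CH2O arm (five-membered alanate), and iodinolysis with retention gives only the Z alkenyl iodide, the future C4=C5 geometry.

Step 2
Reactants: 3 (Z)-3-iodobut-2-en-1-ol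
Product: 4 (Z)-triethyl[(3-iodobut-2-en-1-yl)oxy]silane
Conditions: Et3SiCl, imidazole, CH2Cl2, 0 °C
Reagents that add atoms: chlorotriethylsilane, CC[Si](Cl)(CC)CC
Why: Routine silylation of a primary alcohol; a primary triethylsilyl ether is later the only silyl ether that a Swern oxidation turns directly into an aldehyde.

Step 3
Reactants: 5 propane-1,3-diol
Product: 6 3-[(4-methoxybenzyl)oxy]propan-1-ol
Conditions: NaH (1 equiv), 4-methoxybenzyl chloride, Bu4NI (cat.), THF, 0 °C to rt
Reagents that add atoms: 4-methoxybenzyl chloride, COc1ccc(CCl)cc1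
Why: Williamson monoetherification of the symmetric diol, used in excess, gives the mono-ether.

Step 4
Reactants: 6 mono-PMB ether of propanediol
Product: 7 3-[(4-methoxybenzyl)oxy]propanal
Conditions: TEMPO (10 mol %), PhI(OAc)2, CH2Cl2, rt
Reagents that add atoms: none
Why: Oxoammonium (TEMPO) oxidation of a primary alcohol stops at the aldehyde and leaves the benzyl ether alone.

Step 5
Reactants: 4 Z-alkenyl iodide, 7 aldehyde
Product: 8 (3S,4Z)-1-[(4-methoxybenzyl)oxy]-4-methyl-6-[(triethylsilyl)oxy]hex-4-en-3-ol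
Conditions: CrCl2 (10 mol %), chiral oxazoline–sulfonamide ligand (Kishi type, 11 mol %), Et3N (20 mol %), NiCl2·(2,9-dimethyl-1,10-phenanthroline) (2 mol %), Mn, Cp2ZrCl2, LiCl, MeCN, rt
Reagents that add atoms: none
Why: Catalytic asymmetric Nozaki–Hiyama–Kishi coupling: zerovalent nickel activates the iodide, the alkenyl group passes with retention of Z geometry to ligand-bound trivalent chromium and adds to the Re face of 7 (the ligand antipode is chosen for this), setting C3 as S.

Step 6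
Reactants: 8 allylic alcohol
Product: 9 tert-butyl{[(3S,4Z)-1-[(4-methoxybenzyl)oxy]-4-methyl-6-[(triethylsilyl)oxy]hex-4-en-3-yl]oxy}dimethylsilane
Conditions: tBuMe2SiOTf, 2,6-lutidine, CH2Cl2, −78 °C
Reagents that add atoms: tert-butyldimethylsilyl trifluoromethanesulfonate, CC(C)(C)[Si](C)(C)OS(=O)(=O)C(F)(F)F
Why: Silyl triflate O-silylation of the hindered secondary allylic alcohol does not touch the stereocentre.

Step 7
Reactants: 9 fully protected triol
Product: 10 (3S,4Z)-3-[(tert-butyldimethylsilyl)oxy]-4-methyl-6-[(triethylsilyl)oxy]hex-4-en-1-ol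
Conditions: DDQ, CH2Cl2/pH 7 buffer, 0 °C
Reagents that add atoms: none
Why: Oxidative cleavage of the electron-rich 4-methoxybenzyl ether (hydride abstraction, then hydrolysis) leaves both silyl ethers and the alkene untouched.

Step 8
Reactants: 10 primary alcohol
Product: 11 (3S,4Z)-3-[(tert-butyldimethylsilyl)oxy]-4-methyl-6-[(triethylsilyl)oxy]hex-4-enal
Conditions: Dess–Martin periodinane, NaHCO3, CH2Cl2, 0 °C to rt
Reagents that add atoms: none
Why: Buffered Dess–Martin oxidation gives the β-silyloxy aldehyde without β-elimination.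

Step 9
Reactants: 12 (5R)-5-(hydroxymethyl)dihydrofuran-2(3H)-one
Product: 13 (2R)-5-oxotetrahydrofuran-2-carbaldehyde
Conditions: (COCl)2, DMSO, CH2Cl2, −78 °C; Et3N, −78 to 0 °C
Reagents that add atoms: none
Why: Swern oxidation at low temperature gives the α-oxygenated aldehyde without loss of the future C8 configuration; it is used crude.

Step 10
Reactants: 13 lactone aldehyde
Product: 14 (5R)-5-vinyldihydrofuran-2(3H)-one
Conditions: Ph3PCH3Br, KN(SiMe3)2, THF, 0 °C; then 13, −78 °C to rt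
Reagents that add atoms: methyltriphenylphosphonium bromide, C[P+](c1ccccc1)(c1ccccc1)c1ccccc1.[Br-]
Why: Wittig methylenation is much faster at the aldehyde than at the lactone carbonyl and installs the vinyl group used later in the cross-metathesis.

Step 11
Reactants: 14 vinyl lactone
Product: 16 diethyl [(5R)-2-oxo-5-vinyltetrahydrofuran-3-yl]phosphonate, via enol phosphate 15 (not isolated)
Conditions: LiN(iPr)2 (1.1 equiv), THF, −78 °C; ClP(O)(OEt)2; then LiN(iPr)2 (2.2 equiv), −78 to 0 °C; AcOH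
Reagents that add atoms: diethyl chlorophosphate, CCOP(=O)(Cl)OCC
Why: O-phosphorylation of the lactone enolate and base-induced 1,3-shift of phosphorus from oxygen to carbon (vinyl phosphate to phosphonate rearrangement) give the α-phosphono lactone; its epimeric α-centre disappears in step 15.

Step 12
Reactants: 17 methyl acrylate, 18 formaldehyde (charged as paraformaldehyde)
Product: 19 methyl 2-(hydroxymethyl)acrylate
Conditions: DABCO (cat.), 1,4-dioxane/H2O, rt
Reagents that add atoms: none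
Why: Morita–Baylis–Hillman reaction of the acrylate with formaldehyde.

Step 13
Reactants: 19 methyl 2-(hydroxymethyl)acrylate
Product: 20 methyl 2-(bromomethyl)acrylate
Conditions: PBr3, Et2O, −10 °C to rt
Reagents that add atoms: phosphorus tribromide, BrP(Br)Br
Why: Substitution of the allylic alcohol by bromide through its phosphite ester; the lachrymatory bromide is made fresh.

Step 14
Reactants: 21 tiglic acid
Product: 22 (R)-2-methylbutanoic acid
Conditions: H2 (4 atm), Ru(OAc)2[(R)-H8-BINAP] (0.5 mol %), MeOH, rt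
Reagents that add atoms: none
Why: Carboxylate-directed Noyori-type asymmetric hydrogenation of the trisubstituted acrylic acid; the (R)-diphosphine is expected to give the R acid (about 97% ee, raised by one crystallisation of its salt with whichever enantiopure 1-phenylethylamine enriches the crystals in 22).

Step 15
Reactants: 11 West aldehyde, 16 East phosphono-lactone
Product: 23 (3E,5R)-3-{(3S,4Z)-3-[(tert-butyldimethylsilyl)oxy]-4-methyl-6-[(triethylsilyl)oxy]hex-4-en-1-ylidene}-5-vinyldihydrofuran-2(3H)-one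
Conditions: LiCl, iPr2NEt, MeCN, 0 °C to rt
Reagents that add atoms: none
Why: Horner–Wadsworth–Emmons olefination under Masamune–Roush conditions; the cyclic phosphonate gives mainly the E-alkylidene lactone (vinylic H syn to C=O), which puts C2 and C9 cis on C1=C10 as the later cis-fused oxirane needs.

Step 16
Reactants: 23 alkylidene lactone
Product: 24 (3R,5E,8S,9Z)-8-[(tert-butyldimethylsilyl)oxy]-5-(hydroxymethyl)-9-methyl-11-[(triethylsilyl)oxy]undeca-1,5,9-trien-3-ol
Conditions: iBu2AlH (4 equiv), CH2Cl2, −78 to 0 °C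
Reagents that add atoms: none
Why: 1,2-Reduction of the unsaturated lactone by the aluminium hydride opens it to the primary allylic alcohol (C14) and frees the C8 secondary alcohol with both alkene geometries intact.

Step 17
Reactants: 24 diol
Product: 25 (2R)-1-[(2R,3R)-3-{(2S,3Z)-2-[(tert-butyldimethylsilyl)oxy]-3-methyl-5-[(triethylsilyl)oxy]pent-3-en-1-yl}-2-(hydroxymethyl)oxiran-2-yl]but-3-en-2-ol
Conditions: Ti(OiPr)4 (20 mol %), (−)-diisopropyl (2S,3S)-tartrate (24 mol %), tBuOOH, 4 Å molecular sieves, CH2Cl2, −20 °C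
Reagents that add atoms: tert-butyl hydroperoxide, CC(C)(C)OO
Why: Katsuki–Sharpless asymmetric epoxidation: only the primary trisubstituted allylic alcohol is a fast substrate (the secondary vinyl carbinol and the silylated allylic ethers are not), and the (2S,3S)-tartrate delivers oxygen to the face that gives the 1R,10R oxirane with C2 and C9 cis.

Step 18
Reactants: 25 epoxy diol
Product: 26 (2R)-1-[(2R,3R)-2-{[(tert-butyldimethylsilyl)oxy]methyl}-3-{(2S,3Z)-2-[(tert-butyldimethylsilyl)oxy]-3-methyl-5-[(triethylsilyl)oxy]pent-3-en-1-yl}oxiran-2-yl]but-3-en-2-ol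
Conditions: tBuMe2SiCl, imidazole, CH2Cl2, 0 °C
Reagents that add atoms: tert-butyldimethylsilyl chloride, CC(C)(C)[Si](C)(C)Cl
Why: The primary alcohol is silylated much faster than the secondary allylic one.

Step 19
Reactants: 26 C8 alcohol, 22 (R)-2-methylbutanoic acid
Product: 27 (2R)-1-[(2R,3R)-2-{[(tert-butyldimethylsilyl)oxy]methyl}-3-{(2S,3Z)-2-[(tert-butyldimethylsilyl)oxy]-3-methyl-5-[(triethylsilyl)oxy]pent-3-en-1-yl}oxiran-2-yl]but-3-en-2-yl (2R)-2-methylbutanoate
Conditions: EDC·HCl, DMAP, CH2Cl2, 0 °C to rt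
Reagents that add atoms: none
Why: Steglich-type carbodiimide esterification acylates the only free hydroxyl with retention at C8 and, at 0 °C, without epimerising the α-centre of the acid.

Step 20
Reactants: 27 ester
Product: 28 (2R)-1-[(2R,3R)-2-{[(tert-butyldimethylsilyl)oxy]methyl}-3-{(2S,3Z)-2-[(tert-butyldimethylsilyl)oxy]-3-methyl-5-oxopent-3-en-1-yl}oxiran-2-yl]but-3-en-2-yl (2R)-2-methylbutanoate
Conditions: (COCl)2, DMSO, CH2Cl2, −78 to −40 °C; Et3N, to 0 °C
Reagents that add atoms: none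
Why: Under Swern conditions a primary triethylsilyl ether is converted directly into the aldehyde while tert-butyldimethylsilyl ethers stay, giving the Z-enal without isomerisation.

Step 21
Reactants: 28 Z-enal, 20 methyl 2-(bromomethyl)acrylate
Product: 29 methyl (2Z,4R)-2-(bromomethyl)-5-[(2R,3R)-2-{[(tert-butyldimethylsilyl)oxy]methyl}-3-{(2S,3Z)-2-[(tert-butyldimethylsilyl)oxy]-3-methyl-5-oxopent-3-en-1-yl}oxiran-2-yl]-4-{[(2R)-2-methylbutanoyl]oxy}pent-2-enoate
Conditions: second-generation Hoveyda–Grubbs catalyst (10 mol %), 20 (5 equiv), 2,6-dichloro-1,4-benzoquinone (20 mol %), CH2Cl2, 40 °C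
Reagents that add atoms: none
Why: Ruthenium-catalysed olefin cross-metathesis of the only monosubstituted alkene with the 1,1-disubstituted acrylate (in excess) gives the thermodynamically preferred trisubstituted enoate with the ester trans to C8; the trisubstituted enal alkene is inert.

Step 22
Reactants: 29 seco bromo-ester Z-enal
Product: 31 (1R,3S,4Z,6S,7R,8R,10R)-3,14-bis[(tert-butyldimethylsilyl)oxy]-1,10-epoxy-8-{[(2R)-2-methylbutanoyl]oxy}germacra-4,11(13)-dien-12,6-olide, via hydroxy ester 30 (not isolated)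
Conditions: CrCl2 (20 mol %), chiral carbazole–bis(oxazoline) ligand (22 mol %), iPr2NEt (40 mol %), Mn (3 equiv), Cp2ZrCl2 (1.2 equiv), LiCl, THF, 29 added over 12 h to 2 mM, rt; then PPTS (cat.), CH2Cl2, rt
Reagents that add atoms: none
Why: Proposed new method: a ligand-controlled, chromium-catalysed intramolecular 2-(methoxycarbonyl)allylation with a γ-substituted donor, in which ligand-bound divalent chromium reduces the allylic bromide to an allyl species of trivalent chromium that adds to the enal through a closed chair transition state with the γ-substituent (C8) cis to the CH2–Cr arm, so the C6 alkoxide and C8 end up syn (cis-lactone after loss of methanol), while the ligand selects the Re face of the aldehyde and so fixes 6S,7R against the existing C8 centre, Mn returning chromium to the divalent state and Cp2ZrCl2 freeing it from the alkoxide; the closest known reactions are the intermolecular chromium-catalysed enantioselective 2-(alkoxycarbonyl)allylation of aldehydes with unsubstituted donors and the stoichiometric, ligand-free CrCl2 Barbier macrocyclisation used for ten-membered germacranolides.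

Step 23
Reactants: 31 bis-silyl macrolactone
Product: 32 (1R,3S,4Z,6S,7R,8R,10R)-1,10-epoxy-3,14-dihydroxy-8-{[(2R)-2-methylbutanoyl]oxy}germacra-4,11(13)-dien-12,6-olide (CNP0356520.2)
Conditions: HF·pyridine, pyridine, THF, 0 °C to rt
Reagents that add atoms: none
Why: Buffered fluoride desilylation removes both tert-butyldimethylsilyl ethers without opening the oxirane, migrating the ester or adding to the α-methylene lactone.

**Compound list**

1 | but-2-yn-1-ol | CC#CCO | starting material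
2 | sodium 2,2-bis(2-methoxyethoxy)-3-methyl-2,5-dihydro-1,2-oxaluminol-2-uide (cyclic alkenylaluminate) | CC1=CCO[Al-]1(OCCOC)OCCOC.[Na+] | intermediate
3 | (Z)-3-iodobut-2-en-1-ol | C/C(I)=C/CO | intermediate
4 | (Z)-triethyl[(3-iodobut-2-en-1-yl)oxy]silane | C/C(I)=C/CO[Si](CC)(CC)CC | intermediate
5 | propane-1,3-diol | OCCCO | starting material
6 | 3-[(4-methoxybenzyl)oxy]propan-1-ol | COc1ccc(COCCCO)cc1 | intermediate
7 | 3-[(4-methoxybenzyl)oxy]propanal | COc1ccc(COCCC=O)cc1 | intermediate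
8 | (3S,4Z)-1-[(4-methoxybenzyl)oxy]-4-methyl-6-[(triethylsilyl)oxy]hex-4-en-3-ol | CC[Si](CC)(CC)OC/C=C(/C)[C@@H](O)CCOCc1ccc(OC)cc1 | intermediate
9 | tert-butyl{[(3S,4Z)-1-[(4-methoxybenzyl)oxy]-4-methyl-6-[(triethylsilyl)oxy]hex-4-en-3-yl]oxy}dimethylsilane | CC[Si](CC)(CC)OC/C=C(/C)[C@@H](O[Si](C)(C)C(C)(C)C)CCOCc1ccc(OC)cc1 | intermediate
10 | (3S,4Z)-3-[(tert-butyldimethylsilyl)oxy]-4-methyl-6-[(triethylsilyl)oxy]hex-4-en-1-ol | CC[Si](CC)(CC)OC/C=C(/C)[C@@H](O[Si](C)(C)C(C)(C)C)CCO | intermediate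
11 | (3S,4Z)-3-[(tert-butyldimethylsilyl)oxy]-4-methyl-6-[(triethylsilyl)oxy]hex-4-enal | CC[Si](CC)(CC)OC/C=C(/C)[C@@H](O[Si](C)(C)C(C)(C)C)CC=O | intermediate
12 | (5R)-5-(hydroxymethyl)dihydrofuran-2(3H)-one | OC[C@H]1CCC(=O)O1 | starting material
13 | (2R)-5-oxotetrahydrofuran-2-carbaldehyde | O=C[C@H]1CCC(=O)O1 | intermediate
14 | (5R)-5-vinyldihydrofuran-2(3H)-one | C=C[C@H]1CCC(=O)O1 | intermediate
15 | diethyl (5R)-5-vinyl-4,5-dihydrofuran-2-yl phosphate | C=C[C@H]1CC=C(OP(=O)(OCC)OCC)O1 | intermediate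
16 | diethyl [(5R)-2-oxo-5-vinyltetrahydrofuran-3-yl]phosphonate (both C3 epimers) | C=C[C@H]1CC(P(=O)(OCC)OCC)C(=O)O1 | intermediate
17 | methyl acrylate | C=CC(=O)OC | starting material
18 | formaldehyde (as paraformaldehyde) | C=O | starting material
19 | methyl 2-(hydroxymethyl)acrylate | C=C(CO)C(=O)OC | intermediate
20 | methyl 2-(bromomethyl)acrylate | C=C(CBr)C(=O)OC | intermediate
21 | tiglic acid, (E)-2-methylbut-2-enoic acid | C/C=C(\C)C(=O)O | starting material
22 | (R)-2-methylbutanoic acid | CC[C@@H](C)C(=O)O | intermediate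
23 | (3E,5R)-3-{(3S,4Z)-3-[(tert-butyldimethylsilyl)oxy]-4-methyl-6-[(triethylsilyl)oxy]hex-4-en-1-ylidene}-5-vinyldihydrofuran-2(3H)-one | C=C[C@H]1C/C(=C\C[C@H](O[Si](C)(C)C(C)(C)C)/C(C)=C\CO[Si](CC)(CC)CC)C(=O)O1 | intermediate
24 | (3R,5E,8S,9Z)-8-[(tert-butyldimethylsilyl)oxy]-5-(hydroxymethyl)-9-methyl-11-[(triethylsilyl)oxy]undeca-1,5,9-trien-3-ol | C=C[C@H](O)C/C(CO)=C\C[C@H](O[Si](C)(C)C(C)(C)C)/C(C)=C\CO[Si](CC)(CC)CC | intermediate
25 | (2R)-1-[(2R,3R)-3-{(2S,3Z)-2-[(tert-butyldimethylsilyl)oxy]-3-methyl-5-[(triethylsilyl)oxy]pent-3-en-1-yl}-2-(hydroxymethyl)oxiran-2-yl]but-3-en-2-ol | C=C[C@H](O)C[C@]1(CO)O[C@@H]1C[C@H](O[Si](C)(C)C(C)(C)C)/C(C)=C\CO[Si](CC)(CC)CC | intermediate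
26 | (2R)-1-[(2R,3R)-2-{[(tert-butyldimethylsilyl)oxy]methyl}-3-{(2S,3Z)-2-[(tert-butyldimethylsilyl)oxy]-3-methyl-5-[(triethylsilyl)oxy]pent-3-en-1-yl}oxiran-2-yl]but-3-en-2-ol | C=C[C@H](O)C[C@]1(CO[Si](C)(C)C(C)(C)C)O[C@@H]1C[C@H](O[Si](C)(C)C(C)(C)C)/C(C)=C\CO[Si](CC)(CC)CC | intermediate
27 | (2R)-1-[(2R,3R)-2-{[(tert-butyldimethylsilyl)oxy]methyl}-3-{(2S,3Z)-2-[(tert-butyldimethylsilyl)oxy]-3-methyl-5-[(triethylsilyl)oxy]pent-3-en-1-yl}oxiran-2-yl]but-3-en-2-yl (2R)-2-methylbutanoate | C=C[C@H](OC(=O)[C@H](C)CC)C[C@]1(CO[Si](C)(C)C(C)(C)C)O[C@@H]1C[C@H](O[Si](C)(C)C(C)(C)C)/C(C)=C\CO[Si](CC)(CC)CC | intermediate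
28 | (2R)-1-[(2R,3R)-2-{[(tert-butyldimethylsilyl)oxy]methyl}-3-{(2S,3Z)-2-[(tert-butyldimethylsilyl)oxy]-3-methyl-5-oxopent-3-en-1-yl}oxiran-2-yl]but-3-en-2-yl (2R)-2-methylbutanoate | C=C[C@H](OC(=O)[C@H](C)CC)C[C@]1(CO[Si](C)(C)C(C)(C)C)O[C@@H]1C[C@H](O[Si](C)(C)C(C)(C)C)/C(C)=C\C=O | intermediate
29 | methyl (2Z,4R)-2-(bromomethyl)-5-[(2R,3R)-2-{[(tert-butyldimethylsilyl)oxy]methyl}-3-{(2S,3Z)-2-[(tert-butyldimethylsilyl)oxy]-3-methyl-5-oxopent-3-en-1-yl}oxiran-2-yl]-4-{[(2R)-2-methylbutanoyl]oxy}pent-2-enoate | COC(=O)/C(CBr)=C/[C@H](OC(=O)[C@H](C)CC)C[C@]1(CO[Si](C)(C)C(C)(C)C)O[C@@H]1C[C@H](O[Si](C)(C)C(C)(C)C)/C(C)=C\C=O | intermediate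
30 | methyl (1R,3S,4Z,6S,7S,8R,10R)-3,14-bis[(tert-butyldimethylsilyl)oxy]-1,10-epoxy-6-hydroxy-8-{[(2R)-2-methylbutanoyl]oxy}germacra-4,11(13)-dien-12-oate (same spatial arrangement as 31; C7 reads S while the lactone is open) | C=C(C(=O)OC)[C@H]1[C@@H](O)/C=C(/C)[C@@H](O[Si](C)(C)C(C)(C)C)C[C@H]2O[C@@]2(CO[Si](C)(C)C(C)(C)C)C[C@H]1OC(=O)[C@H](C)CC | intermediate
31 | (1R,3S,4Z,6S,7R,8R,10R)-3,14-bis[(tert-butyldimethylsilyl)oxy]-1,10-epoxy-8-{[(2R)-2-methylbutanoyl]oxy}germacra-4,11(13)-dien-12,6-olide | C=C1C(=O)O[C@H]2/C=C(/C)[C@@H](O[Si](C)(C)C(C)(C)C)C[C@H]3O[C@@]3(CO[Si](C)(C)C(C)(C)C)C[C@@H](OC(=O)[C@H](C)CC)[C@@H]12 | intermediate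
32 | (1R,3S,4Z,6S,7R,8R,10R)-1,10-epoxy-3,14-dihydroxy-8-{[(2R)-2-methylbutanoyl]oxy}germacra-4,11(13)-dien-12,6-olide (CNP0356520.2) | C=C1C(=O)O[C@H]2/C=C(/C)[C@@H](O)C[C@H]3O[C@@]3(CO)C[C@@H](OC(=O)[C@H](C)CC)[C@@H]12 | target

**Step count and risks**

Total step count: 23. Longest linear sequence: 15 steps (steps 1, 2, 5–8 and 15–23; the path through steps 3 and 4 is equally long).

Steps most likely to fail:

Step 22 (the new macrocyclisation). Risks are 1,4-elimination of the C8 carboxylate from the allylchromium, oligomerisation, and a mismatched ligand/substrate pairing. The fallback uses known chemistry, sets out from 26 and returns at 31. The C8 hydroxyl is capped instead of acylated (Et3SiOTf, 2,6-lutidine) to give the C8 triethylsilyl ether of 26 F1. Swern oxidation, which touches only the primary silyl ether, gives the corresponding Z-enal F2, and cross-metathesis with 20 gives the C8 triethylsilyl ether analogue of 29 F3. The ring is then closed by the established ligand-free, stoichiometric Barbier macrocyclisation (CrCl2, 10 equiv, THF, 2 mM; then PPTS), under substrate control and with a silyloxy group that cannot leave, to give the C8 triethylsilyl ether analogue of 31 F4. HF·pyridine/pyridine at 0 °C removes only the secondary triethylsilyl ether to give the C8 alcohol F5, and EDC·HCl/DMAP esterification with 22 gives 31.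

Step 5 (enantioselectivity of the catalytic alkenyl transfer may be too low). The fallback sets out from 4 and 7 and returns at 8; the stereocentre is set by ketone reduction instead of by the C–C coupling. Ligand-free coupling (CrCl2, 4 equiv; NiCl2, 1 mol %; DMF) gives the racemic form of 8 F6. Dess–Martin oxidation gives (4Z)-1-[(4-methoxybenzyl)oxy]-4-methyl-6-[(triethylsilyl)oxy]hex-4-en-3-one F7. Corey–Bakshi–Shibata reduction with the (R)-methyl oxazaborolidine and BH3·SMe2 then gives 8.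

Step 15 (E/Z ratio of the alkylidene lactone; β-elimination of the silyloxy group from 11). The fallback sets out from 14 and 11 and returns at 23, replacing the phosphonate olefination by aldol addition and dehydration. The lithium enolate of 14 (LiN(iPr)2, THF, −78 °C) adds to 11 to give the β-hydroxy lactone F8. MsCl/Et3N gives its mesylate F9, and DBU-induced E1cB elimination gives the thermodynamically favoured E-alkylidene lactone 23.

Further compounds
F1 | step 22 | C8 triethylsilyl ether of 26 | C=C[C@H](O[Si](CC)(CC)CC)C[C@]1(CO[Si](C)(C)C(C)(C)C)O[C@@H]1C[C@H](O[Si](C)(C)C(C)(C)C)/C(C)=C\CO[Si](CC)(CC)CC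
F2 | step 22 | Z-enal from F1 (C8 triethylsilyl ether analogue of 28) | C=C[C@H](O[Si](CC)(CC)CC)C[C@]1(CO[Si](C)(C)C(C)(C)C)O[C@@H]1C[C@H](O[Si](C)(C)C(C)(C)C)/C(C)=C\C=O
F3 | step 22 | C8 triethylsilyl ether analogue of 29 | COC(=O)/C(CBr)=C/[C@H](O[Si](CC)(CC)CC)C[C@]1(CO[Si](C)(C)C(C)(C)C)O[C@@H]1C[C@H](O[Si](C)(C)C(C)(C)C)/C(C)=C\C=O
F4 | step 22 | C8 triethylsilyl ether analogue of 31 (same configuration) | C=C1C(=O)O[C@H]2/C=C(/C)[C@@H](O[Si](C)(C)C(C)(C)C)C[C@H]3O[C@@]3(CO[Si](C)(C)C(C)(C)C)C[C@@H](O[Si](CC)(CC)CC)[C@@H]12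
F5 | step 22 | C8 alcohol (8-deacyl analogue of 31) | C=C1C(=O)O[C@H]2/C=C(/C)[C@@H](O[Si](C)(C)C(C)(C)C)C[C@H]3O[C@@]3(CO[Si](C)(C)C(C)(C)C)C[C@@H](O)[C@@H]12
F6 | step 5 | racemic (4Z)-1-[(4-methoxybenzyl)oxy]-4-methyl-6-[(triethylsilyl)oxy]hex-4-en-3-ol | CC[Si](CC)(CC)OC/C=C(/C)C(O)CCOCc1ccc(OC)cc1
F7 | step 5 | (4Z)-1-[(4-methoxybenzyl)oxy]-4-methyl-6-[(triethylsilyl)oxy]hex-4-en-3-one | CC[Si](CC)(CC)OC/C=C(/C)C(=O)CCOCc1ccc(OC)cc1
F8 | step 15 | (5R)-3-{(3S,4Z)-3-[(tert-butyldimethylsilyl)oxy]-1-hydroxy-4-methyl-6-[(triethylsilyl)oxy]hex-4-en-1-yl}-5-vinyldihydrofuran-2(3H)-one (mixture at the two new centres) | C=C[C@H]1CC(C(O)C[C@H](O[Si](C)(C)C(C)(C)C)/C(C)=C\CO[Si](CC)(CC)CC)C(=O)O1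
F9 | step 15 | methanesulfonate of F8 | C=C[C@H]1CC(C(OS(C)(=O)=O)C[C@H](O[Si](C)(C)C(C)(C)C)/C(C)=C\CO[Si](CC)(CC)CC)C(=O)O1
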